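**Assumption:** the target is taken exactly as the SMILES given: (7S,8S,8aS) in the bicycle (7‑OH/8‑OH cis, H8/H8a trans) and (1E,3S,4R,5R) in the side chain (3‑OH/4‑OH anti, 4‑OH/5‑Me anti).

## Retrosynthetic overview

1. Target ⇐ ynenone 16: the pyran (ring B) is closed last by 6‑endo oxa‑Michael addition (O2–C3), after C1 is added to C8a as formaldehyde (C1–C8a).
2. Dienynone 14 ⇐ core alkyne 13 + propargylic diol 7 by E‑selective head‑to‑head alkyne cross‑dimerisation (C3–C1′).
3. Cyclohexenone 13 (ring A; C7 and C8 set) ⇐ α‑ketol ring expansion of acetyl cyclopentenol 12 (C8 shifts from C6 to the acetyl carbon) ⇐ (S)‑4‑silyloxycyclopentenone 8 by alkynylation, 1,3‑oxidative transposition and acyl‑anion addition.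
4. Diol 7 ⇐ chelation‑controlled MeMgBr addition to hydroxy ynone 5 ⇐ AlMe3 opening of Sharpless epoxy alcohol 3 ⇐ (E)‑pent‑2‑enal 1.
5. Ring order: purchased cyclopentene → ring A by expansion → ring B last.

## Route

**Step 1**
Reactants: 1 (E)-pent-2-enal
Product: 2 rac-(E)-1-(trimethylsilyl)hept-4-en-1-yn-3-ol
Conditions: TMSC≡CH, n-BuLi, THF, −78 °C; then 1, −78 → 0 °C; H2O
Reagents that add atoms: lithium (trimethylsilyl)acetylide, [Li]C#C[Si](C)(C)C, made in the flask from ethynyltrimethylsilane, C#C[Si](C)(C)C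
Why: 1,2-addition of a lithium acetylide to an enal (carbonyl alkynylation); the racemic carbinol centre is only a handle for step 2 and is oxidised away in step 4.

**Step 2**
Reactants: 2 rac-(E)-1-(trimethylsilyl)hept-4-en-1-yn-3-ol
Product: 3 (1S)-1-[(2S,3S)-3-ethyloxiran-2-yl]-3-(trimethylsilyl)prop-2-yn-1-ol
Conditions: Ti(Oi-Pr)4 (10 mol %), L-(+)-DIPT (12 mol %), t-BuOOH (0.55 equiv), 4 Å MS, CH2Cl2, −20 °C
Reagents that add atoms: tert-butyl hydroperoxide, CC(C)(C)OO
Why: Sharpless asymmetric epoxidation run as a kinetic resolution of a secondary (E)-allylic alcohol: the L-(+)-tartrate catalyst epoxidises (R)-2 fast and on one alkene face, giving the erythro epoxy alcohol (at most 50 %) whose (2S,3S)-oxirane carbons become C4′ and C5′, while (S)-2 is left behind.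

**Step 3**
Reactants: 3 (1S)-1-[(2S,3S)-3-ethyloxiran-2-yl]-3-(trimethylsilyl)prop-2-yn-1-ol
Product: 4 (3S,4R,5R)-5-methyl-1-(trimethylsilyl)hept-1-yne-3,4-diol
Conditions: AlMe3 (3 equiv), hexane/CH2Cl2, −20 → 0 °C; aq. potassium sodium tartrate
Reagents that add atoms: trimethylaluminium, C[Al](C)C
Why: trialkylaluminium opening of a 2,3-epoxy alcohol: methyl is delivered to the distal epoxide carbon with inversion (SN2), which sets C5′ (R) and leaves the C4′–O bond (R) untouched, so 4‑OH and 5‑Me are anti.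

**Step 4**
Reactants: 4 (3S,4R,5R)-5-methyl-1-(trimethylsilyl)hept-1-yne-3,4-diol
Product: 5 (4R,5R)-4-hydroxy-5-methyl-1-(trimethylsilyl)hept-1-yn-3-one
Conditions: MnO2 (20 equiv), CH2Cl2, 23 °C
Reagents that add atoms: none
Why: chemoselective MnO2 oxidation of the propargylic alcohol beside an unactivated secondary alcohol; the neutral conditions do not epimerise C4′.

**Step 5**
Reactants: 5 (4R,5R)-4-hydroxy-5-methyl-1-(trimethylsilyl)hept-1-yn-3-one
Product: 7 (3S,4R,5R)-3,5-dimethylhept-1-yne-3,4-diol, via silyl alkyne diol 6 (not isolated)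
Conditions: MeMgBr (3.5 equiv), THF, −78 → −20 °C; then MeOH, K2CO3 (0.2 equiv), 23 °C; H2O
Reagents that add atoms: methylmagnesium bromide, C[Mg]Br
Why: Cram-chelate-controlled Grignard addition: the magnesium alkoxide of the α-hydroxyl and the ynone carbonyl form a five-membered chelate and methyl adds anti to the sec-butyl group, setting C3′ (S; 3‑OH/4‑OH anti); methanolysis then removes the alkynyl silyl group.

**Step 6**
Reactants: 8 (4S)-4-[(tert-butyldimethylsilyl)oxy]cyclopent-2-en-1-one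
Product: 9 (1RS,4S)-4-[(tert-butyldimethylsilyl)oxy]-1-ethynylcyclopent-2-en-1-ol
Conditions: HC≡CMgBr (1.5 equiv), THF, −78 → 0 °C; H2O
Reagents that add atoms: ethynylmagnesium bromide, C#C[Mg]Br
Why: 1,2-addition of an alkynyl Grignard reagent to the enone carbonyl; the new carbinol centre is erased in step 7, and the C8 stereocentre (S) comes from the purchased enone.

**Step 7**
Reactants: 9 (1RS,4S)-4-[(tert-butyldimethylsilyl)oxy]-1-ethynylcyclopent-2-en-1-ol
Product: 10 (5S)-5-[(tert-butyldimethylsilyl)oxy]-3-ethynylcyclopent-2-en-1-one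
Conditions: pyridinium chlorochromate [C5H5NH][CrO3Cl] (2 equiv), 4 Å MS, CH2Cl2, 23 °C
Reagents that add atoms: pyridinium chlorochromate, [O-][Cr](=O)(=O)Cl.c1cc[nH+]cc1
Why: Dauben oxidative 1,3-transposition: the tertiary allylic chromate ester undergoes a [3,3] shift and the secondary chromate is oxidised, which moves the carbonyl next to C8 and leaves the alkyne on the enone β-carbon (future C4a); no stereocentre is touched.

**Step 8**
Reactants: 10 (5S)-5-[(tert-butyldimethylsilyl)oxy]-3-ethynylcyclopent-2-en-1-one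
Product: 12 1-[(1R,5S)-5-[(tert-butyldimethylsilyl)oxy]-3-ethynyl-1-hydroxycyclopent-2-en-1-yl]ethan-1-one, via ethoxyvinyl carbinol 11 (not isolated)
Conditions: ethyl vinyl ether, t-BuLi, THF, −78 → 0 °C; CeCl3, then 10 (2.5 equiv of reagent; the first equivalent is taken up by the alkyne C–H), −78 °C; then 0.5 M HCl, THF, 0 °C
Reagents that add atoms: 1-ethoxyvinyllithium, [Li]C(=C)OCC, made in the flask from ethyl vinyl ether, C=COCC; water, O
Why: acyl-anion-equivalent addition (1-ethoxyvinyl metal) to the ketone anti to the adjacent silyloxy group (Felkin-type control), so the new tertiary OH at C6 (R) is cis to C8–O; mild enol ether hydrolysis then unmasks the acetyl group.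

**Step 9**
Reactants: 12 1-[(1R,5S)-5-[(tert-butyldimethylsilyl)oxy]-3-ethynyl-1-hydroxycyclopent-2-en-1-yl]ethan-1-one
Product: 13 (5S,6S)-5-[(tert-butyldimethylsilyl)oxy]-3-ethynyl-6-hydroxy-6-methylcyclohex-2-en-1-one
Conditions: Al(Ot-Bu)3 (1.2 equiv), PhMe, 60 °C; aq. potassium sodium tartrate
Reagents that add atoms: none
Why: α-ketol (acyloin) rearrangement with ring expansion: in the syn aluminium chelate of carbinol oxygen and acetyl carbonyl, C8 shifts suprafacially from C6 to the acetyl carbon with retention, so the new C7–OH lies on the face of the former C6–O (cis to C8–O, 7S); relief of cyclopentene strain and formation of the conjugated enynone drive the shift and drain any alkenyl-shift isomer back through the reversible manifold.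

**Step 10**
Reactants: 13 (5S,6S)-5-[(tert-butyldimethylsilyl)oxy]-3-ethynyl-6-hydroxy-6-methylcyclohex-2-en-1-one; 7 (3S,4R,5R)-3,5-dimethylhept-1-yne-3,4-diol
Product: 14 (5S,6S)-5-[(tert-butyldimethylsilyl)oxy]-3-[(3E,5S,6R,7R)-5,6-dihydroxy-5,7-dimethylnon-3-en-1-yn-1-yl]-6-hydroxy-6-methylcyclohex-2-en-1-one
Conditions: RhCl(PPh3)3 (5 mol %), PhMe, 50 °C; 7 (1.3 equiv) added over 8 h
Reagents that add atoms: none
Why: Proposed new method: hydroxyl-directed, rhodium-catalysed head-to-head cross-dimerisation (formal syn-hydroalkynylation) of two different terminal alkynes with a conjugated ynenone as the C–H donor; the more acidic ynenone C(sp)–H adds to rhodium, the slowly added propargylic alcohol 7 binds through its tertiary OH and inserts into Rh–H with hydride going to the internal carbon, and C(sp)–C(sp2) reductive elimination forms the C3–C1′ bond and the E-alkene; the closest known reaction type is the rhodium-catalysed E-selective head-to-head dimerisation of tertiary propargylic alcohols and their cross-dimerisation with aryl- or silylacetylenes.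

**Step 11**
Reactants: 14 (5S,6S)-5-[(tert-butyldimethylsilyl)oxy]-3-[(3E,5S,6R,7R)-5,6-dihydroxy-5,7-dimethylnon-3-en-1-yn-1-yl]-6-hydroxy-6-methylcyclohex-2-en-1-one
Product: 15 (5S,6S)-5-[(tert-butyldimethylsilyl)oxy]-6-methyl-1,6-bis[(trimethylsilyl)oxy]-3-[(3E,5S,6R,7R)-5,7-dimethyl-5,6-bis[(trimethylsilyl)oxy]non-3-en-1-yn-1-yl]cyclohexa-1,3-diene
Conditions: TMSOTf (5 equiv), Et3N (7 equiv), CH2Cl2, 0 °C
Reagents that add atoms: trimethylsilyl trifluoromethanesulfonate, C[Si](C)(C)OS(=O)(=O)C(F)(F)F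
Why: soft enolisation to a silyl dienol ether: C7 is quaternary, so only the γ-protons at C8a can be removed and the linear 1-silyloxy-1,3-diene forms, while the three hydroxyls are silylated at the same time.

**Step 12**
Reactants: 15 (5S,6S)-5-[(tert-butyldimethylsilyl)oxy]-6-methyl-1,6-bis[(trimethylsilyl)oxy]-3-[(3E,5S,6R,7R)-5,7-dimethyl-5,6-bis[(trimethylsilyl)oxy]non-3-en-1-yn-1-yl]cyclohexa-1,3-diene
Product: 16 (4S,5S,6S)-5-[(tert-butyldimethylsilyl)oxy]-3-[(3E,5S,6R,7R)-5,6-dihydroxy-5,7-dimethylnon-3-en-1-yn-1-yl]-6-hydroxy-4-(hydroxymethyl)-6-methylcyclohex-2-en-1-one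
Conditions: 37 % aq. CH2O (10 equiv), Yb(OTf)3 (20 mol %), THF, 23 °C; then 0.5 M HCl, 0 °C
Reagents that add atoms: formaldehyde, C=O
Why: vinylogous Mukaiyama aldol (lanthanide-triflate-catalysed hydroxymethylation in aqueous medium): the dienol ether reacts at its γ-carbon C8a, which restores the enone, and formaldehyde enters anti to the neighbouring OTBS group (future 8aS); the acid work-up cleaves the TMS ethers.

**Step 13**
Reactants: 16 (4S,5S,6S)-5-[(tert-butyldimethylsilyl)oxy]-3-[(3E,5S,6R,7R)-5,6-dihydroxy-5,7-dimethylnon-3-en-1-yn-1-yl]-6-hydroxy-4-(hydroxymethyl)-6-methylcyclohex-2-en-1-one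
Product: 18 (7S,8S,8aS)-3-[(1E,3S,4R,5R)-3,4-dihydroxy-3,5-dimethylhept-1-en-1-yl]-7,8-dihydroxy-7-methyl-1,7,8,8a-tetrahydro-6H-isochromen-6-one, via silylated isochromenone 17 (not isolated)
Conditions: TBAF (3 equiv), THF, 0 → 23 °C; H2O
Reagents that add atoms: none
Why: fluoride-mediated cascade: the primary alkoxide adds 6-endo-dig to the ynenone (1,6-oxa-Michael addition), protonation at C4 gives the doubly vinylogous ester of ring B, and the TBS ether is then cleaved; C8a can epimerise through the dienolate and rests in the trans-diaxial H8/H8a arrangement of the target.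

## Compound list

1 | (E)-pent-2-enal | CC/C=C/C=O | starting material
2 | rac-(E)-1-(trimethylsilyl)hept-4-en-1-yn-3-ol | CC/C=C/C(O)C#C[Si](C)(C)C | intermediate
3 | (1S)-1-[(2S,3S)-3-ethyloxiran-2-yl]-3-(trimethylsilyl)prop-2-yn-1-ol | CC[C@@H]1O[C@H]1[C@@H](O)C#C[Si](C)(C)C | intermediate
4 | (3S,4R,5R)-5-methyl-1-(trimethylsilyl)hept-1-yne-3,4-diol | CC[C@@H](C)[C@@H](O)[C@@H](O)C#C[Si](C)(C)C | intermediate
5 | (4R,5R)-4-hydroxy-5-methyl-1-(trimethylsilyl)hept-1-yn-3-one | CC[C@@H](C)[C@@H](O)C(=O)C#C[Si](C)(C)C | intermediate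
6 | (3S,4R,5R)-3,5-dimethyl-1-(trimethylsilyl)hept-1-yne-3,4-diol (not isolated) | CC[C@@H](C)[C@@H](O)[C@@](C)(O)C#C[Si](C)(C)C | intermediate
7 | (3S,4R,5R)-3,5-dimethylhept-1-yne-3,4-diol | CC[C@@H](C)[C@@H](O)[C@@](C)(O)C#C | intermediate
8 | (4S)-4-[(tert-butyldimethylsilyl)oxy]cyclopent-2-en-1-one | O=C1C=C[C@@H](O[Si](C)(C)C(C)(C)C)C1 | starting material
9 | (1RS,4S)-4-[(tert-butyldimethylsilyl)oxy]-1-ethynylcyclopent-2-en-1-ol (C1 epimers) | C#CC1(O)C=C[C@@H](O[Si](C)(C)C(C)(C)C)C1 | intermediate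
10 | (5S)-5-[(tert-butyldimethylsilyl)oxy]-3-ethynylcyclopent-2-en-1-one | O=C1C=C(C#C)C[C@@H]1O[Si](C)(C)C(C)(C)C | intermediate
11 | (1R,5S)-5-[(tert-butyldimethylsilyl)oxy]-1-(1-ethoxyethenyl)-3-ethynylcyclopent-2-en-1-ol (not isolated) | CCOC(=C)[C@@]1(O)C=C(C#C)C[C@@H]1O[Si](C)(C)C(C)(C)C | intermediate
12 | 1-[(1R,5S)-5-[(tert-butyldimethylsilyl)oxy]-3-ethynyl-1-hydroxycyclopent-2-en-1-yl]ethan-1-one (1-OH cis to 5-OTBS) | CC(=O)[C@@]1(O)C=C(C#C)C[C@@H]1O[Si](C)(C)C(C)(C)C | intermediate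
13 | (5S,6S)-5-[(tert-butyldimethylsilyl)oxy]-3-ethynyl-6-hydroxy-6-methylcyclohex-2-en-1-one (6-OH cis to 5-OTBS) | C#CC1=CC(=O)[C@@](C)(O)[C@@H](O[Si](C)(C)C(C)(C)C)C1 | intermediate
14 | (5S,6S)-5-[(tert-butyldimethylsilyl)oxy]-3-[(3E,5S,6R,7R)-5,6-dihydroxy-5,7-dimethylnon-3-en-1-yn-1-yl]-6-hydroxy-6-methylcyclohex-2-en-1-one | CC[C@@H](C)[C@@H](O)[C@@](C)(O)/C=C/C#CC1=CC(=O)[C@@](C)(O)[C@@H](O[Si](C)(C)C(C)(C)C)C1 | intermediate
15 | (5S,6S)-5-[(tert-butyldimethylsilyl)oxy]-6-methyl-1,6-bis[(trimethylsilyl)oxy]-3-[(3E,5S,6R,7R)-5,7-dimethyl-5,6-bis[(trimethylsilyl)oxy]non-3-en-1-yn-1-yl]cyclohexa-1,3-diene | CC[C@@H](C)[C@@H](O[Si](C)(C)C)[C@@](C)(O[Si](C)(C)C)/C=C/C#CC1=C[C@H](O[Si](C)(C)C(C)(C)C)[C@](C)(O[Si](C)(C)C)C(O[Si](C)(C)C)=C1 | intermediate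
16 | (4S,5S,6S)-5-[(tert-butyldimethylsilyl)oxy]-3-[(3E,5S,6R,7R)-5,6-dihydroxy-5,7-dimethylnon-3-en-1-yn-1-yl]-6-hydroxy-4-(hydroxymethyl)-6-methylcyclohex-2-en-1-one | CC[C@@H](C)[C@@H](O)[C@@](C)(O)/C=C/C#CC1=CC(=O)[C@@](C)(O)[C@@H](O[Si](C)(C)C(C)(C)C)[C@@H]1CO | intermediate
17 | (7S,8S,8aS)-8-[(tert-butyldimethylsilyl)oxy]-3-[(1E,3S,4R,5R)-3,4-dihydroxy-3,5-dimethylhept-1-en-1-yl]-7-hydroxy-7-methyl-1,7,8,8a-tetrahydro-6H-isochromen-6-one (not isolated) | CC[C@@H](C)[C@@H](O)[C@@](C)(O)/C=C/C1=CC2=CC(=O)[C@@](C)(O)[C@@H](O[Si](C)(C)C(C)(C)C)[C@@H]2CO1 | intermediate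
18 | (7S,8S,8aS)-3-[(1E,3S,4R,5R)-3,4-dihydroxy-3,5-dimethylhept-1-en-1-yl]-7,8-dihydroxy-7-methyl-1,7,8,8a-tetrahydro-6H-isochromen-6-one (CNP0291643.4) | CC[C@@H](C)[C@@H](O)[C@@](C)(O)/C=C/C1=CC2=CC(=O)[C@@](C)(O)[C@@H](O)[C@@H]2CO1 | target

## Step count and risks

Total: 13 steps. Longest linear sequence: 9 steps (steps 1–5, then 10–13); the core branch contributes steps 6–9.

**Steps most likely to fail**

- **Step 10 (the new cross-dimerisation).** Risks are homodimers of either alkyne, head-to-tail isomers, and the ynenone acting as acceptor. Fallback by known chemistry, setting out from 7: hydrozirconation–iodination (Cp2Zr(H)Cl, 3.5 equiv, THF, 23 °C; then I2) gives (1E,3S,4R,5R)-1-iodo-3,5-dimethylhept-1-ene-3,4-diol F1. Sonogashira coupling of F1 and 13 (Pd(PPh3)4, CuI, Et3N, THF, 23 °C) comes back to the route at 14.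

- **Step 9 (ring expansion).** Risks are migration of the alkenyl carbon C5 instead of C8, partial reaction through a non-chelated transition state (C7 epimer), and ionisation of the tertiary allylic alcohol by the Lewis acid. The fallback sets out from 12 and changes from a Lewis-acid shift of the silyl ether to an alkoxide-driven shift of the unprotected cis-diol. HF·pyridine (THF, 0 °C) gives 1-[(1R,5S)-3-ethynyl-1,5-dihydroxycyclopent-2-en-1-yl]ethan-1-one F2. Its magnesium bis-alkoxide (MgBr2·OEt2, i-Pr2NEt, THF, 40 °C) holds O6, O8 and the acetyl oxygen on one metal, and the α-oxido substituent makes C8 the better migrating group, so the base-type α-ketol shift gives (5S,6S)-3-ethynyl-5,6-dihydroxy-6-methylcyclohex-2-en-1-one F3. TBSCl/imidazole silylates only the secondary hydroxyl and comes back at 13.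

- **Step 12 (γ-hydroxymethylation).** Risks are α- instead of γ-attack, hydrolysis of the dienol ether before C–C bond formation, and double hydroxymethylation. The fallback sets out from 14 and replaces the silyl dienol ether by a Lewis-acid-shielded lithium dienolate. TMSCl/imidazole gives (5S,6S)-5-[(tert-butyldimethylsilyl)oxy]-3-[(3E,5S,6R,7R)-5,7-dimethyl-5,6-bis[(trimethylsilyl)oxy]non-3-en-1-yn-1-yl]-6-methyl-6-[(trimethylsilyl)oxy]cyclohex-2-en-1-one F4. The ketone is complexed to aluminium tris(2,6-diphenylphenoxide), Al(OC6H3Ph2)3, deprotonated at the γ-position with lithium tetramethylpiperidide (PhMe/THF, −78 °C) and treated with monomeric formaldehyde (directed vinylogous aldol at C8a); 0.5 M HCl work-up comes back at 16.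

## Further compounds

F1 | step 10 | (1E,3S,4R,5R)-1-iodo-3,5-dimethylhept-1-ene-3,4-diol | CC[C@@H](C)[C@@H](O)[C@@](C)(O)/C=C/I
F2 | step 9 | 1-[(1R,5S)-3-ethynyl-1,5-dihydroxycyclopent-2-en-1-yl]ethan-1-one | CC(=O)[C@@]1(O)C=C(C#C)C[C@@H]1O
F3 | step 9 | (5S,6S)-3-ethynyl-5,6-dihydroxy-6-methylcyclohex-2-en-1-one | C#CC1=CC(=O)[C@@](C)(O)[C@@H](O)C1
F4 | step 12 | (5S,6S)-5-[(tert-butyldimethylsilyl)oxy]-3-[(3E,5S,6R,7R)-5,7-dimethyl-5,6-bis[(trimethylsilyl)oxy]non-3-en-1-yn-1-yl]-6-methyl-6-[(trimethylsilyl)oxy]cyclohex-2-en-1-one | CC[C@@H](C)[C@@H](O[Si](C)(C)C)[C@@](C)(O[Si](C)(C)C)/C=C/C#CC1=CC(=O)[C@@](C)(O[Si](C)(C)C)[C@@H](O[Si](C)(C)C(C)(C)C)C1
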